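## Retrosynthetic overview

1. The two esters go on last: the C8 angelate by acylation of an 8α-alcohol, the C4 anisate by Mitsunobu inversion of a 4β-alcohol on a trans-fused hydroazulenone.
2. The angular 8a-methyl comes from hydroxyl-directed cyclopropanation of a C8=C8a enol ether and opening of the derived cyclopropanol; the C8 ketone so unmasked pulls the C5=C6 alkene into the C6=C7 position.
3. The seven-membered ring is made by a (4+3) union that forms C7–C8 and C3a–C4: tandem cyclopropanation/Cope rearrangement of an alkoxy(cyclopentenyl)carbene chromium complex (C8, C8a, C3a) with a 1-silyloxy-3-methylbutadiene (C4–C7).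
4. Ring order: five-membered ring first (from 3-ethoxycyclopentenone, the C3 carbinol set by asymmetric enone epoxidation), seven-membered ring second, in the key step.
5. Enabling feature: the C8 oxygen between quaternary C8a and the C6=C7 alkene makes the seven-membered ring a masked 1-alkoxycyclohepta-1,4-diene (C8=C8a, C5=C6), the retron of a 1-alkoxy-1,2-dialkenylcyclopropane Cope rearrangement; C4–C7 with the C6 methyl and the C4 oxygen is an intact prenal-derived dienyl ether.

Key step: step 8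

Remark: azulene locants are used for all bicyclic compounds (C3 carbinol, C3a/C8a ring fusion, C4 anisate carbon, C8 angelate carbon), the target is the (3R,3aS,4S,8R,8aS) isomer, and angelic anhydride is taken to be a purchasable reagent.

## Route

Step 1
Reactants: 1 3-ethoxycyclopent-2-en-1-one
Product: 3 3-(propan-2-yl)cyclopent-2-en-1-one, via magnesium alkoxide 2 (not isolated)
Conditions: i-PrMgCl, CeCl3, THF, 0 °C; then 1 M HCl, rt
Reagents that add atoms: isopropylmagnesium chloride, CC(C)[Mg]Cl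
Why: Stork–Danheiser sequence, in which 1,2-addition to the vinylogous ester and acid hydrolysis with carbonyl transposition should give the 3-substituted enone; no stereocentre is set.

Step 2
Reactants: 3 3-(propan-2-yl)cyclopent-2-en-1-one
Product: 4 (1S,5R)-5-(propan-2-yl)-6-oxabicyclo[3.1.0]hexan-2-one
Conditions: 50% aq. H2O2, 9-amino-9-deoxy-epi-quinine bis(trifluoroacetate) (10 mol %; the quinidine-derived pseudoenantiomer if that one leads to the (1S,5R) series), dioxane, 35 °C
Reagents that add atoms: hydrogen peroxide, OO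
Why: Iminium-catalysed nucleophilic (Weitz–Scheffer type) epoxidation of a cyclic enone should set the tertiary C–O centre that becomes C3 of the target, the catalyst enantiomer fixing its absolute configuration and the cis ring fusion fixing the second centre.

Step 3
Reactants: 4 (1S,5R)-5-(propan-2-yl)-6-oxabicyclo[3.1.0]hexan-2-one
Product: 6 (3R)-3-hydroxy-3-(propan-2-yl)cyclopent-1-ene-1-carbaldehyde, via enol ether 5 (not isolated)
Conditions: Ph3P(CH2OMe)Cl, KN(SiMe3)2, THF, −78 → 0 °C; then 1 M HCl, THF, 0 °C → rt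
Reagents that add atoms: (methoxymethyl)triphenylphosphonium chloride, COC[P+](c1ccccc1)(c1ccccc1)c1ccccc1.[Cl-]; water, O
Why: Wittig methoxymethylenation followed by enol ether hydrolysis should give a β,γ-epoxy aldehyde equivalent that opens by vinylogous β-elimination to the γ-hydroxy enal, the C–O bond at the tertiary carbon staying intact so that its configuration is retained.

Step 4
Reactants: 6 (3R)-3-hydroxy-3-(propan-2-yl)cyclopent-1-ene-1-carbaldehyde
Product: 7 (3R)-3-hydroxy-3-(propan-2-yl)cyclopent-1-ene-1-carboxylic acid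
Conditions: NaClO2, NaH2PO4, 2-methylbut-2-ene, t-BuOH/H2O, 0 °C → rt
Reagents that add atoms: sodium chlorite, [Na+].[O-]Cl=O
Why: Pinnick oxidation should convert the enal into the acid without touching the alkene or the tertiary alcohol.

Step 5
Reactants: 7 (3R)-3-hydroxy-3-(propan-2-yl)cyclopent-1-ene-1-carboxylic acid
Product: 9 (3R)-3-(propan-2-yl)-3-(trimethylsilyloxy)cyclopent-1-ene-1-carbonyl chloride, via bis-silyl derivative 8 (not isolated)
Conditions: (Me3Si)2NH, Me3SiCl (cat.), CH2Cl2, 40 °C; concentrate; (COCl)2, DMF (cat.), CH2Cl2, 0 °C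
Reagents that add atoms: hexamethyldisilazane, C[Si](C)(C)N[Si](C)(C)C; oxalyl chloride, ClC(=O)C(Cl)=O
Why: Silylation of both hydroxyl functions and Vilsmeier-type conversion of the silyl ester into the acid chloride under neutral conditions should leave the tertiary silyl ether intact.

Step 6
Reactants: 9 (3R)-3-(propan-2-yl)-3-(trimethylsilyloxy)cyclopent-1-ene-1-carbonyl chloride
Product: 12 pentacarbonyl{[(4-methoxyphenyl)methoxy][(3R)-3-(propan-2-yl)-3-(trimethylsilyloxy)cyclopent-1-en-1-yl]methylidene}chromium, via sodium acyl chromate 10 (not isolated), via acetoxycarbene complex 11 (not isolated)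
Conditions: Na2Cr(CO)5 (from Cr(CO)6 and NaC10H8, THF, −78 °C), then 9, −78 → 0 °C; solvent changed to CH2Cl2; AcBr, −40 °C; 4-methoxybenzyl alcohol, −40 → 0 °C
Reagents that add atoms: disodium pentacarbonylchromate, [Na+].[Na+].O=C=[Cr-2](=C=O)(=C=O)(=C=O)=C=O; 4-methoxybenzyl alcohol, COc1ccc(CO)cc1
Why: Acylation of the pentacarbonylchromate dianion by the acid chloride, O-acetylation of the acyl chromate and alcohol exchange at the acyloxycarbene should give the alkoxy(alkenyl) Fischer carbene complex with an oxidatively removable O-substituent; no stereocentre is touched.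

Step 7
Reactants: 13 3-methylbut-2-enal
Product: 14 tert-butyl(dimethyl){[(1E)-3-methylbuta-1,3-dien-1-yl]oxy}silane
Conditions: t-BuMe2SiOTf, Et3N, Et2O, 0 °C → rt
Reagents that add atoms: tert-butyldimethylsilyl trifluoromethanesulfonate, CC(C)(C)[Si](C)(C)OS(=O)(=O)C(F)(F)F
Why: O-silylation of the enal with γ-deprotonation (soft dienolisation) should give the (E)-1-silyloxy diene.

Step 8
Reactants: 12 pentacarbonyl{[(4-methoxyphenyl)methoxy][(3R)-3-(propan-2-yl)-3-(trimethylsilyloxy)cyclopent-1-en-1-yl]methylidene}chromium; 14 tert-butyl(dimethyl){[(1E)-3-methylbuta-1,3-dien-1-yl]oxy}silane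
Product: 17 (3R,3aS,4R)-4-{[tert-butyl(dimethyl)silyl]oxy}-8-[(4-methoxyphenyl)methoxy]-6-methyl-3-(propan-2-yl)-1,2,3,3a,4,7-hexahydroazulen-3-ol, via dialkenylcyclopropane 15 (not isolated), via trimethylsilyl ether 16 (not isolated)
Conditions: 14 (3 equiv), toluene, 80 °C, sealed tube, argon; then K2CO3, MeOH, 0 °C → rt
Reagents that add atoms: none
Why: The electrophilic carbene carbon of 12 (future C8) is transferred to the terminal 1,1-disubstituted C=C of 14 (future C7 and C6) to give the cis-1,2-dialkenylcyclopropane 15, which at the same temperature undergoes a Cope rearrangement that forms C3a–C4 and cleaves C6–C8, so that C7–C8 and C3a–C4 are made in one operation. The closest known reaction type is the tandem cyclopropanation/Cope rearrangement (formal (4+3) cycloaddition) of alkenyl(alkoxy)carbene complexes of chromium, molybdenum and tungsten with electron-rich 1,3-dienes. The three-membered ring closes by (2+1) carbene transfer and the seven-membered ring by the suprafacial [3,3] shift through a boat transition state, a ring expansion of the cyclopropane and not a closure of an open chain. The relative configuration at C3a and C4 (3a-H and 4-H cis, hence 4β-OSi) should follow from the boat transition state with the E enol ether and the ring-locked E cyclopentenyl group, and the absolute sense from the C3 stereocentre, bond formation at C3a taking place anti to the isopropyl group. The step needs carbene transfer to outrun Diels–Alder addition to the alkenyl group and needs attack at the CH2 terminus of the diene: the first should be secured by the trisubstituted cyclopentenyl C=C next to the fully substituted C3, the second by the vinylogous enol ether polarisation that makes the unhindered terminus the most nucleophilic carbon.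

Step 9
Reactants: 17 (3R,3aS,4R)-4-{[tert-butyl(dimethyl)silyl]oxy}-8-[(4-methoxyphenyl)methoxy]-6-methyl-3-(propan-2-yl)-1,2,3,3a,4,7-hexahydroazulen-3-ol
Product: 18 (3R,3aS,4R,8S,8aR)-4-{[tert-butyl(dimethyl)silyl]oxy}-8-[(4-methoxyphenyl)methoxy]-6-methyl-3-(propan-2-yl)-8,8a-methano-1,2,3,3a,4,7,8,8a-octahydroazulen-3-ol (CH2 bridge between C8 and C8a on the face of the 3-OH)
Conditions: Et2Zn, CH2I2, CH2Cl2, −10 → 0 °C
Reagents that add atoms: diiodomethane, ICI
Why: Hydroxyl-directed Simmons–Smith (Furukawa) cyclopropanation, in which the zinc alkoxide of the tertiary 3-OH should deliver methylene to the β face of the electron-rich C8=C8a enol ether, setting C8a (future angular methyl cis to 3-OH and trans to 3a-H) and leaving the isolated C5=C6 alkene alone.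

Step 10
Reactants: 18 (3R,3aS,4R,8S,8aR)-4-{[tert-butyl(dimethyl)silyl]oxy}-8-[(4-methoxyphenyl)methoxy]-6-methyl-3-(propan-2-yl)-8,8a-methano-1,2,3,3a,4,7,8,8a-octahydroazulen-3-ol
Product: 21 (3R,3aS,4R,8aS)-4-{[tert-butyl(dimethyl)silyl]oxy}-3-hydroxy-6,8a-dimethyl-3-(propan-2-yl)-1,2,3,3a,4,5-hexahydroazulen-8(8aH)-one, via cyclopropanol 19 (not isolated), via deconjugated enone 20 (not isolated)
Conditions: DDQ, CH2Cl2/pH 7 buffer, 0 °C; then K2CO3, MeOH, rt
Reagents that add atoms: none
Why: Oxidative removal of the 4-methoxybenzyl group gives a cyclopropanol whose base-induced opening (homoenolate protonation, cleavage of the C8–CH2 bond) should unveil the C8 ketone and the angular methyl with retention at C8a, and the same base should move the β,γ-alkene into conjugation (C6=C7).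

Step 11
Reactants: 21 (3R,3aS,4R,8aS)-4-{[tert-butyl(dimethyl)silyl]oxy}-3-hydroxy-6,8a-dimethyl-3-(propan-2-yl)-1,2,3,3a,4,5-hexahydroazulen-8(8aH)-one
Product: 22 (3R,3aS,4R,8aS)-3,4-dihydroxy-6,8a-dimethyl-3-(propan-2-yl)-1,2,3,3a,4,5-hexahydroazulen-8(8aH)-one
Conditions: Bu4NF, AcOH, THF, 0 °C → rt
Reagents that add atoms: none
Why: Buffered fluoride desilylation should free the 4β-alcohol without base-induced elimination next to the enone.

Step 12
Reactants: 22 (3R,3aS,4R,8aS)-3,4-dihydroxy-6,8a-dimethyl-3-(propan-2-yl)-1,2,3,3a,4,5-hexahydroazulen-8(8aH)-one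
Product: 23 (3R,3aS,4S,8aS)-3-hydroxy-6,8a-dimethyl-8-oxo-3-(propan-2-yl)-1,2,3,3a,4,5,8,8a-octahydroazulen-4-yl 4-methoxybenzoate
Conditions: 4-MeOC6H4CO2H, PPh3, DIAD, toluene, 0 °C → rt
Reagents that add atoms: 4-methoxybenzoic acid, COc1ccc(cc1)C(=O)O
Why: Mitsunobu esterification should displace the axial 4β-oxyphosphonium group by the carboxylate with inversion to give the equatorial 4α-ester, the tertiary alcohol not reacting.

Step 13
Reactants: 23 (3R,3aS,4S,8aS)-3-hydroxy-6,8a-dimethyl-8-oxo-3-(propan-2-yl)-1,2,3,3a,4,5,8,8a-octahydroazulen-4-yl 4-methoxybenzoate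
Product: 24 (3R,3aS,4S,8R,8aS)-3,8-dihydroxy-6,8a-dimethyl-3-(propan-2-yl)-1,2,3,3a,4,5,8,8a-octahydroazulen-4-yl 4-methoxybenzoate
Conditions: LiBH(s-Bu)3, THF, −78 °C; aq. NH4Cl
Reagents that add atoms: none
Why: 1,2-Reduction of the β,β-disubstituted enone by a bulky trialkylborohydride, which should approach along the peripheral (equatorial) trajectory and not across the α face, giving the pseudo-axial 8α-alcohol trans to the angular methyl (the β-substituent suppresses conjugate reduction).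

Step 14
Reactants: 24 (3R,3aS,4S,8R,8aS)-3,8-dihydroxy-6,8a-dimethyl-3-(propan-2-yl)-1,2,3,3a,4,5,8,8a-octahydroazulen-4-yl 4-methoxybenzoate
Product: 25 (3R,3aS,4S,8R,8aS)-3-hydroxy-6,8a-dimethyl-8-{[(2Z)-2-methylbut-2-enoyl]oxy}-3-(propan-2-yl)-1,2,3,3a,4,5,8,8a-octahydroazulen-4-yl 4-methoxybenzoate
Conditions: LiN(SiMe3)2, angelic anhydride, THF, −20 → 0 °C
Reagents that add atoms: angelic anhydride ((2Z)-2-methylbut-2-enoic anhydride), C/C=C(/C)C(=O)OC(=O)C(/C)=C\C
Why: Acylation of the lithium alkoxide of the secondary alcohol with the symmetrical anhydride at low temperature, without a nucleophilic amine catalyst, should give the angelate without Z-to-E isomerisation, the tertiary alkoxide being too hindered to react.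

## Compound list

1 | 3-ethoxycyclopent-2-en-1-one | CCOC1=CC(=O)CC1 | starting material
2 | 3-ethoxy-1-(propan-2-yl)cyclopent-2-en-1-ol (present as its chloromagnesium alkoxide; racemic) | CCOC1=CC(O)(C(C)C)CC1 | intermediate
3 | 3-(propan-2-yl)cyclopent-2-en-1-one | CC(C)C1=CC(=O)CC1 | intermediate
4 | (1S,5R)-5-(propan-2-yl)-6-oxabicyclo[3.1.0]hexan-2-one | O=C1CC[C@@]2(O[C@H]12)C(C)C | intermediate
5 | (1R,5R)-2-(methoxymethylidene)-5-(propan-2-yl)-6-oxabicyclo[3.1.0]hexane (E/Z mixture) | COC=C1CC[C@@]2(O[C@H]12)C(C)C | intermediate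
6 | (3R)-3-hydroxy-3-(propan-2-yl)cyclopent-1-ene-1-carbaldehyde | O=CC1=C[C@](O)(C(C)C)CC1 | intermediate
7 | (3R)-3-hydroxy-3-(propan-2-yl)cyclopent-1-ene-1-carboxylic acid | OC(=O)C1=C[C@](O)(C(C)C)CC1 | intermediate
8 | trimethylsilyl (3R)-3-(propan-2-yl)-3-(trimethylsilyloxy)cyclopent-1-ene-1-carboxylate | C[Si](C)(C)OC(=O)C1=C[C@](O[Si](C)(C)C)(C(C)C)CC1 | intermediate
9 | (3R)-3-(propan-2-yl)-3-(trimethylsilyloxy)cyclopent-1-ene-1-carbonyl chloride | ClC(=O)C1=C[C@](O[Si](C)(C)C)(C(C)C)CC1 | intermediate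
10 | sodium pentacarbonyl{[(3R)-3-(propan-2-yl)-3-(trimethylsilyloxy)cyclopent-1-en-1-yl]carbonyl}chromate | [Na+].O=C([Cr-](=C=O)(=C=O)(=C=O)(=C=O)=C=O)C1=C[C@](O[Si](C)(C)C)(C(C)C)CC1 | intermediate
11 | pentacarbonyl{(acetyloxy)[(3R)-3-(propan-2-yl)-3-(trimethylsilyloxy)cyclopent-1-en-1-yl]methylidene}chromium | CC(=O)OC(=[Cr](=C=O)(=C=O)(=C=O)(=C=O)=C=O)C1=C[C@](O[Si](C)(C)C)(C(C)C)CC1 | intermediate
12 | pentacarbonyl{[(4-methoxyphenyl)methoxy][(3R)-3-(propan-2-yl)-3-(trimethylsilyloxy)cyclopent-1-en-1-yl]methylidene}chromium | COc1ccc(COC(=[Cr](=C=O)(=C=O)(=C=O)(=C=O)=C=O)C2=C[C@](O[Si](C)(C)C)(C(C)C)CC2)cc1 | intermediate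
13 | 3-methylbut-2-enal | CC(C)=CC=O | starting material
14 | tert-butyl(dimethyl){[(1E)-3-methylbuta-1,3-dien-1-yl]oxy}silane | C=C(C)/C=C/O[Si](C)(C)C(C)(C)C | intermediate
15 | tert-butyl({(E)-2-[(1R,2R)-2-[(4-methoxyphenyl)methoxy]-1-methyl-2-{(3R)-3-(propan-2-yl)-3-(trimethylsilyloxy)cyclopent-1-en-1-yl}cyclopropyl]ethenyl}oxy)dimethylsilane (the two alkenyl groups cis) | COc1ccc(CO[C@@]2(C3=C[C@](O[Si](C)(C)C)(C(C)C)CC3)C[C@]2(C)/C=C/O[Si](C)(C)C(C)(C)C)cc1 | intermediate
16 | tert-butyl{[(3R,3aS,4R)-8-[(4-methoxyphenyl)methoxy]-6-methyl-3-(propan-2-yl)-3-(trimethylsilyloxy)-1,2,3,3a,4,7-hexahydroazulen-4-yl]oxy}dimethylsilane | COc1ccc(COC2=C3CC[C@@](O[Si](C)(C)C)(C(C)C)[C@@H]3[C@H](O[Si](C)(C)C(C)(C)C)C=C(C)C2)cc1 | intermediate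
17 | (3R,3aS,4R)-4-{[tert-butyl(dimethyl)silyl]oxy}-8-[(4-methoxyphenyl)methoxy]-6-methyl-3-(propan-2-yl)-1,2,3,3a,4,7-hexahydroazulen-3-ol | COc1ccc(COC2=C3CC[C@@](O)(C(C)C)[C@@H]3[C@H](O[Si](C)(C)C(C)(C)C)C=C(C)C2)cc1 | intermediate
18 | (3R,3aS,4R,8S,8aR)-4-{[tert-butyl(dimethyl)silyl]oxy}-8-[(4-methoxyphenyl)methoxy]-6-methyl-3-(propan-2-yl)-8,8a-methano-1,2,3,3a,4,7,8,8a-octahydroazulen-3-ol (CH2 bridge cis to 3-OH) | COc1ccc(CO[C@]23C[C@@]34CC[C@@](O)(C(C)C)[C@@H]4[C@H](O[Si](C)(C)C(C)(C)C)C=C(C)C2)cc1 | intermediate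
19 | (3R,3aS,4R,8S,8aR)-4-{[tert-butyl(dimethyl)silyl]oxy}-6-methyl-3-(propan-2-yl)-8,8a-methano-1,2,3,3a,4,7,8,8a-octahydroazulene-3,8-diol | O[C@]23C[C@@]34CC[C@@](O)(C(C)C)[C@@H]4[C@H](O[Si](C)(C)C(C)(C)C)C=C(C)C2 | intermediate
20 | (3R,3aS,4R,8aS)-4-{[tert-butyl(dimethyl)silyl]oxy}-3-hydroxy-6,8a-dimethyl-3-(propan-2-yl)-1,2,3,3a,4,7-hexahydroazulen-8(8aH)-one | O=C1CC(C)=C[C@@H](O[Si](C)(C)C(C)(C)C)[C@@H]2[C@]1(C)CC[C@@]2(O)C(C)C | intermediate
21 | (3R,3aS,4R,8aS)-4-{[tert-butyl(dimethyl)silyl]oxy}-3-hydroxy-6,8a-dimethyl-3-(propan-2-yl)-1,2,3,3a,4,5-hexahydroazulen-8(8aH)-one | O=C1C=C(C)C[C@@H](O[Si](C)(C)C(C)(C)C)[C@@H]2[C@]1(C)CC[C@@]2(O)C(C)C | intermediate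
22 | (3R,3aS,4R,8aS)-3,4-dihydroxy-6,8a-dimethyl-3-(propan-2-yl)-1,2,3,3a,4,5-hexahydroazulen-8(8aH)-one | O=C1C=C(C)C[C@@H](O)[C@@H]2[C@]1(C)CC[C@@]2(O)C(C)C | intermediate
23 | (3R,3aS,4S,8aS)-3-hydroxy-6,8a-dimethyl-8-oxo-3-(propan-2-yl)-1,2,3,3a,4,5,8,8a-octahydroazulen-4-yl 4-methoxybenzoate | O=C1C=C(C)C[C@H](OC(=O)c2ccc(OC)cc2)[C@@H]2[C@]1(C)CC[C@@]2(O)C(C)C | intermediate
24 | (3R,3aS,4S,8R,8aS)-3,8-dihydroxy-6,8a-dimethyl-3-(propan-2-yl)-1,2,3,3a,4,5,8,8a-octahydroazulen-4-yl 4-methoxybenzoate | O[C@@H]1C=C(C)C[C@H](OC(=O)c2ccc(OC)cc2)[C@@H]2[C@]1(C)CC[C@@]2(O)C(C)C | intermediate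
25 | (3R,3aS,4S,8R,8aS)-3-hydroxy-6,8a-dimethyl-8-{[(2Z)-2-methylbut-2-enoyl]oxy}-3-(propan-2-yl)-1,2,3,3a,4,5,8,8a-octahydroazulen-4-yl 4-methoxybenzoate | C/C=C(/C)C(=O)O[C@@H]1C=C(C)C[C@H](OC(=O)c2ccc(OC)cc2)[C@@H]2[C@]1(C)CC[C@@]2(O)C(C)C | target

## Step count and risks

Total step count: 14. Longest linear sequence: 13 steps (steps 1–6 and 8–14).

Steps most likely to fail:

1. The (4+3) union, step 8. What may go wrong: Diels–Alder addition of the diene across the alkenyl C=C of the carbene complex may outpace carbene transfer at 80 °C, or bond formation at C3a may occur on the isopropyl face. The fallback sets out from acid chloride 9 and returns to the route at enone 21. The acyl chromate 10 is O-acetylated as in step 6, and the acetoxycarbene complex 11 is not exchanged with the alcohol but treated with diene 14 at −30 → 0 °C. Acyloxycarbene complexes transfer the carbene carbon to 1,3-dienes far below the temperature at which the hindered alkenyl group reacts as a dienophile, so after Cope rearrangement this should give the enol acetate (3R,3aS,4R)-4-{[tert-butyl(dimethyl)silyl]oxy}-6-methyl-3-(propan-2-yl)-3-(trimethylsilyloxy)-1,2,3,3a,4,7-hexahydroazulen-8-yl acetate F1. Citric acid in MeOH then removes the tertiary trimethylsilyl group to give the hydroxy enol acetate (3R,3aS,4R)-4-{[tert-butyl(dimethyl)silyl]oxy}-3-hydroxy-6-methyl-3-(propan-2-yl)-1,2,3,3a,4,7-hexahydroazulen-8-yl acetate F2. Hydroxyl-directed cyclopropanation (Et2Zn, CH2I2) gives the cyclopropyl acetate (3R,3aS,4R,8S,8aR)-4-{[tert-butyl(dimethyl)silyl]oxy}-3-hydroxy-6-methyl-3-(propan-2-yl)-8,8a-methano-1,2,3,3a,4,7,8,8a-octahydroazulen-8-yl acetate F3. K2CO3 in MeOH cleaves the acetate and opens the cyclopropanol 19, which goes on through 20 to 21.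

2. The enone reduction, step 13. What may go wrong: hydride delivery to the α face, anti to the angular methyl, would give the 8β-epimer. The fallback sets out from ketone 23 and returns at alcohol 24: the reduction is done with an NADPH-dependent ketoreductase (alcohol dehydrogenase class, glucose/glucose dehydrogenase cofactor recycling, aqueous buffer with a cosolvent), the enzyme being picked from a panel for hydride delivery to the face syn to the angular methyl, so that the sense is set by the enzyme and not by the substrate. No new compound arises (entry F0).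

3. The Mitsunobu esterification, step 12. What may go wrong: anti elimination of the activated axial 4-oxyphosphonium group (anti-periplanar to 3a-H) instead of substitution at the hindered carbinol. The fallback sets out from diol 22 and returns at ester 23. Dess–Martin oxidation of the secondary alcohol gives the dione (3R,3aR,8aS)-3-hydroxy-6,8a-dimethyl-3-(propan-2-yl)-1,2,3,3a,5,8a-hexahydroazulene-4,8-dione F4. Evans–Saksena reduction (Me4NBH(OAc)3, AcOH/MeCN, −30 °C) of this β-hydroxy ketone, with hydride delivered from the boron bound to the 3-OH, should give the 1,3-anti diol (3R,3aS,4S,8aS)-3,4-dihydroxy-6,8a-dimethyl-3-(propan-2-yl)-1,2,3,3a,4,5-hexahydroazulen-8(8aH)-one F5. Acylation of its equatorial 4α-alcohol with 4-methoxybenzoyl chloride (pyridine, DMAP) gives 23 with retention.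

## Further compounds

F1 | step 8 | (3R,3aS,4R)-4-{[tert-butyl(dimethyl)silyl]oxy}-6-methyl-3-(propan-2-yl)-3-(trimethylsilyloxy)-1,2,3,3a,4,7-hexahydroazulen-8-yl acetate | CC(=O)OC1=C2CC[C@@](O[Si](C)(C)C)(C(C)C)[C@@H]2[C@H](O[Si](C)(C)C(C)(C)C)C=C(C)C1
F2 | step 8 | (3R,3aS,4R)-4-{[tert-butyl(dimethyl)silyl]oxy}-3-hydroxy-6-methyl-3-(propan-2-yl)-1,2,3,3a,4,7-hexahydroazulen-8-yl acetate | CC(=O)OC1=C2CC[C@@](O)(C(C)C)[C@@H]2[C@H](O[Si](C)(C)C(C)(C)C)C=C(C)C1
F3 | step 8 | (3R,3aS,4R,8S,8aR)-4-{[tert-butyl(dimethyl)silyl]oxy}-3-hydroxy-6-methyl-3-(propan-2-yl)-8,8a-methano-1,2,3,3a,4,7,8,8a-octahydroazulen-8-yl acetate | CC(=O)O[C@]23C[C@@]34CC[C@@](O)(C(C)C)[C@@H]4[C@H](O[Si](C)(C)C(C)(C)C)C=C(C)C2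
F0 | step 13 | none | none
F4 | step 12 | (3R,3aR,8aS)-3-hydroxy-6,8a-dimethyl-3-(propan-2-yl)-1,2,3,3a,5,8a-hexahydroazulene-4,8-dione | O=C1C=C(C)CC(=O)[C@@H]2[C@]1(C)CC[C@@]2(O)C(C)C
F5 | step 12 | (3R,3aS,4S,8aS)-3,4-dihydroxy-6,8a-dimethyl-3-(propan-2-yl)-1,2,3,3a,4,5-hexahydroazulen-8(8aH)-one | O=C1C=C(C)C[C@H](O)[C@@H]2[C@]1(C)CC[C@@]2(O)C(C)C
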